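Saturday's flask had 4.00 h at 25 °C. I called these its warm hours, the time a flask spends at that temperature. Thursday's flask had 8.0 h of them. I wanted to know which count leaves more E.

| flask | D | Q | temperature | remark | time |
|---|---|---|---|---|---|
| ash | 0.050 M | 0.13 µM | −12 °C | run made earlier |  |
| cedar | 0.050 M | 0.20 µM | 15 °C | run made earlier |  |
| elm | 0.10 M | 0.26 µM | −12 °C | run made earlier |  |
| Thursday's | 0.050 M | 0.26 µM | 25 °C |  | 8.0 h |
| Friday's | 0.050 M | 0.26 µM | 0 °C |  | 8.0 h |
| Tuesday's | 0.050 M | 0.26 µM | −25 °C |  | 8.0 h |
| Saturday's | 0.050 M | 0.26 µM |  | at −25 °C until 4.0 h, from then on at 25 °C | 8.0 h |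

| run | time / h | E / % | D / % |
|---|---|---|---|
| ash | 2.50 | 0 | 98.7 |
| ash | 4.00 | 1.1 | 99.4 |
| ash | 8.00 | 1.1 | 99.0 |
| ash | 15.0 | 3.1 | 99.9 |
| ash | 30.0 | 3.3 | 97.2 |
| cedar | 0.667 | 5.1 | 94.1 |
| cedar | 2.00 | 12.3 | 87.5 |
| cedar | 3.00 | 18.0 | 81.0 |
| cedar | 5.00 | 23.6 | 74.3 |
| cedar | 8.00 | 27.6 | 65.9 |
| elm | 2.50 | 2.0 | 100.9 |
| elm | 8.00 | 0 | 98.0 |
| elm | 12.0 | 1.1 | 98.2 |
| elm | 20.0 | 3.3 | 98.0 |
| elm | 30.0 | 2.1 | 98.3 |

(standard deviation of a reading: 1 percentage point)

- what may be going on: Q -> G; D + Q <-> Z; Z <-> Q + E; E <-> X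

1. which flask leads in amount of E, in percent of the D charged ("all alike" within 1.5 percentage points) (Thursday's / Friday's / Tuesday's / Saturday's / all alike)
2. how much E is there at the end, in percent of the D charged: Thursday's
3. how much E is there at the end, in percent of the D charged: Friday's
4. how much E is there at the end, in percent of the D charged: Tuesday's
5. how much E is there at the end, in percent of the D charged: Saturday's

I began with the cold. Elm, with as much Q as Saturday's flask, held 2.1% E after 30.0 h, and it was warmer than Saturday's first stretch. At that pace, the cold 4.0 h of Saturday's flask yielded hardly any of its charge. So I counted that stretch as a pause, taking Q to be unharmed. Saturday's end should then match Thursday's flask at 4.00 h.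

Next I read the cedar table row against row. The part of the charge in neither D nor E I took as X: 1.00%, 2.10% and 6.50% at 3.00 h, 5.00 h and 8.00 h. D used over X gained is E made over E drained. This balance read 6.09 in the earlier stretch and 1.91 in the later one. With a scatter of 1 percentage point per reading, these are rough. E is the intermediate of a consecutive reaction, and it tops out where the balance crosses one. Cedar's readings pointed towards that crossing at its last row.

Per unit of Q, the pace of E in cedar's first row, at 15 °C, was 45.2 times ash's average over its whole 30.0 h at −12 °C. This ratio was rough, since it set a first row against a long average and not against ash's early pace. Carried on to 25 °C, that gave a further 4.10 times. Assuming the drain sped up alike, cedar's 8.00 h shrank to 1.95 h. That is less than 4.00 h, so I reckoned Thursday's flask spent its later warm hours losing E, and I chose Saturday's flask. I reckoned no level.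

The forecast also chose Saturday's, at 29% (16% to 44%), with 24% for Thursday's, 9% for Friday's and 0.2% for Tuesday's, since “the enzyme survives the cold, makes a similar amount late, and has less time to lose E”.

Saturday's flask ended with 40.7% E, Thursday's with 36.9%, Friday's with 7.77% and Tuesday's with 0.299%, so Saturday's led. At its end, Saturday's flask made E 1.08 times as fast as it used it up, each step taken net. So after 4.00 h it stood just short of the crossing, later than my 1.95 h. Thursday's flask at 4.00 h held 40.7% E, level with Saturday's 40.7% at 8.00 h.

    Q → G (k = 0.00780 /h, Ea = 222 kJ/mol)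
    D + Q ⇌ Z (K = 13.0 /M, k = 3.30 × 10⁷ /M/h, Ea = 33.0 kJ/mol, ΔH = 22.0 kJ/mol)
    Z ⇌ Q + E (K = 0.120 M, k = 1.50 × 10⁵ /h, Ea = 60.0 kJ/mol, ΔH = 49.0 kJ/mol)
    E ⇌ X (K = 1.90, k = 0.170 /h, Ea = 91.0 kJ/mol, ΔH = −3.00 kJ/mol)
    (constants at 25 °C)

A reading of Saturday's flask at 20 h has 16.0 h warm hours, more than Thursday's 8.0 h. That places its E between Thursday's 36.9% at 8.00 h and 28.2% at 80.0 h. It holds 30.5%.

The earlier runs and the new flask are calculated with constants of no real substance; noise was put on by code.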